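**Retrosynthetic overview**
1. Target acid ⇐ S-ethyl thioester; the C3–CH2 bond is cut by a TiCl4-mediated Mukaiyama aldol-type addition of the silyl ketene thioacetal of S-ethyl thioacetate to the peroxycarbenium ion of a 3-methoxy-1,2-dioxolane (sets C3, trans to the side chain).
2. Methoxydioxolane ⇐ β-silylperoxy methyl ketone ⇐ β-hydroperoxy alcohol ⇐ H2O2 opening, with inversion, of an enantioenriched 2,2,4-trisubstituted oxetane (sets C5).
3. Oxetane ⇐ 1,3-diol ⇐ Sharpless epoxy alcohol of an (E)-3-methylalk-2-en-1-ol, built from (R)-citronellal (source of the side-chain methyl centre) by alkyne homologation and carboalumination.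
4. Styryl diene tail: Julia–Kocienski olefination of the ozonolysis aldehyde with a tetrazolyl sulfone made through a Johnson–Claisen rearrangement.
5. Ring order: oxirane (step 7, opened in step 10), oxetane (step 12, opened in step 15), 1,2-dioxolane last (step 18); the benzene ring is bought.

Assumption: carbinol and ketal centres that are erased later are carried as epimer mixtures, and commercial (R)-citronellal of at least 97% ee supplies the side-chain methyl centre.

**Route**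

Step 1
Reactants: 1 1-phenylprop-2-en-1-ol (racemic); 2 triethyl orthoacetate
Product: 4 ethyl (4E)-5-phenylpent-4-enoate, via ketene acetal 3 (not isolated)
Conditions: EtCO2H (cat.), excess 2, 140 °C, EtOH distilled off
Reagents that add atoms: none
Why: Johnson–Claisen rearrangement, in which the chair [3,3] shift of the mixed ketene acetal with phenyl equatorial gives the conjugated E-styrene almost exclusively.

Step 2
Reactants: 4 ethyl (4E)-5-phenylpent-4-enoate
Product: 5 (4E)-5-phenylpent-4-en-1-ol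
Conditions: LiAlH4, Et2O, 0 °C
Reagents that add atoms: none
Why: Hydride reduction of the ester to the primary alcohol, which leaves the styrene untouched.

Step 3
Reactants: 5 (4E)-5-phenylpent-4-en-1-ol
Product: 6 1-phenyl-5-{[(4E)-5-phenylpent-4-en-1-yl]sulfanyl}-1H-tetrazole
Conditions: 1-phenyl-1H-tetrazole-5-thiol, PPh3, DIAD, THF, 0 °C → rt
Reagents that add atoms: 1-phenyl-1H-tetrazole-5-thiol (Sc1nnnn1-c1ccccc1)
Why: Mitsunobu thioetherification of an unhindered primary alcohol with an acidic heteroaryl thiol.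

Step 4
Reactants: 6 1-phenyl-5-{[(4E)-5-phenylpent-4-en-1-yl]sulfanyl}-1H-tetrazole
Product: 7 1-phenyl-5-{[(4E)-5-phenylpent-4-en-1-yl]sulfonyl}-1H-tetrazole
Conditions: (NH4)6Mo7O24·4H2O (cat.), 30% H2O2, EtOH, 0 °C → rt
Reagents that add atoms: hydrogen peroxide (OO)
Why: (NH4)6Mo7O24-catalysed sulfide-to-sulfone oxidation is much faster than epoxidation of the styrene.

Step 5
Reactants: 8 (R)-citronellal
Product: 9 (4R)-4,8-dimethylnon-7-en-1-yne
Conditions: dimethyl (1-diazo-2-oxopropyl)phosphonate, K2CO3, MeOH, 0 °C → rt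
Reagents that add atoms: dimethyl (1-diazo-2-oxopropyl)phosphonate (CC(=O)C(=[N+]=[N-])P(=O)(OC)OC)
Why: Ohira–Bestmann (Seyferth–Gilbert) homologation of the aldehyde to the terminal alkyne, with the stereocentre β to the carbonyl and therefore not epimerisable.

Step 6
Reactants: 9 (4R)-4,8-dimethylnon-7-en-1-yne
Product: 12 (2E,5R)-3,5,9-trimethyldeca-2,8-dien-1-ol, via alkenylalane 10 (not isolated), via lithium alanate 11 (not isolated)
Conditions: AlMe3, Cp2ZrCl2 (0.25 equiv), CH2Cl2, 0 °C → rt; volatiles removed; n-BuLi, hexane/THF, −78 °C; (CH2O)n, → rt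
Reagents that add atoms: trimethylaluminium (C[Al](C)C); formaldehyde from paraformaldehyde (C=O)
Why: Negishi Cp2ZrCl2-catalysed carboalumination adds Me–Al syn with methyl on the internal carbon, and hydroxymethylation of the alanate with retention gives only the E-trisubstituted allylic alcohol while the remote trisubstituted alkene is inert.

Step 7
Reactants: 12 (2E,5R)-3,5,9-trimethyldeca-2,8-dien-1-ol
Product: 13 [(2S,3S)-3-[(2R)-2,6-dimethylhept-5-en-1-yl]-3-methyloxiran-2-yl]methanol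
Conditions: Ti(OiPr)4 (10 mol%), L-(+)-diethyl tartrate (12 mol%), t-BuOOH, 4 Å MS, CH2Cl2, −20 °C
Reagents that add atoms: tert-butyl hydroperoxide (CC(C)(C)OO)
Why: Sharpless asymmetric epoxidation, in which L-(+)-tartrate gives the (2S,3S)-epoxide of an (E)-3-methylalk-2-en-1-ol (as with geraniol) under reagent control (about 95:5 expected), only the allylic alkene reacting.

Step 8
Reactants: 13 [(2S,3S)-3-[(2R)-2,6-dimethylhept-5-en-1-yl]-3-methyloxiran-2-yl]methanol
Product: 14 (2R,3S)-3-[(2R)-2,6-dimethylhept-5-en-1-yl]-3-methyloxirane-2-carbaldehyde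
Conditions: Dess–Martin periodinane, NaHCO3, CH2Cl2, 0 °C → rt
Reagents that add atoms: none
Why: Buffered Dess–Martin oxidation gives the epoxy aldehyde without opening the epoxide (the C2 descriptor changes only because of CIP priorities).

Step 9
Reactants: 14 (2R,3S)-3-[(2R)-2,6-dimethylhept-5-en-1-yl]-3-methyloxirane-2-carbaldehyde
Product: 15 1-[(2S,3S)-3-[(2R)-2,6-dimethylhept-5-en-1-yl]-3-methyloxiran-2-yl]ethan-1-ol
Conditions: MeMgBr, THF, −78 °C
Reagents that add atoms: methylmagnesium bromide (C[Mg]Br)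
Why: Grignard addition to the aldehyde is far faster than epoxide opening at −78 °C, and the new carbinol centre forms as a mixture that is erased by oxidation in step 17.

Step 10
Reactants: 15 1-[(2S,3S)-3-[(2R)-2,6-dimethylhept-5-en-1-yl]-3-methyloxiran-2-yl]ethan-1-ol
Product: 16 (4S,6R)-4,6,10-trimethylundec-9-ene-2,4-diol
Conditions: NaAlH2(OCH2CH2OMe)2, THF, 0 °C → rt
Reagents that add atoms: none
Why: Hydroxyl-directed reduction of a 2,3-epoxy alcohol, in which hydride is delivered intramolecularly from the alkoxyaluminate to the epoxide carbon next to the carbinol, so the tertiary C–O bond and its (S) configuration are untouched.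

Step 11
Reactants: 16 (4S,6R)-4,6,10-trimethylundec-9-ene-2,4-diol
Product: 17 (4S,6R)-4-hydroxy-4,6,10-trimethylundec-9-en-2-yl 4-methylbenzenesulfonate
Conditions: TsCl, pyridine, DMAP (cat.), CH2Cl2, 0 °C → rt
Reagents that add atoms: 4-methylbenzenesulfonyl chloride (Cc1ccc(cc1)S(=O)(=O)Cl)
Why: Sulfonylation distinguishes the secondary from the tertiary hydroxyl on steric grounds.

Step 12
Reactants: 17 (4S,6R)-4-hydroxy-4,6,10-trimethylundec-9-en-2-yl 4-methylbenzenesulfonate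
Product: 18 (2S)-2-[(2R)-2,6-dimethylhept-5-en-1-yl]-2,4-dimethyloxetane
Conditions: KOtBu, THF, 0 °C → rt
Reagents that add atoms: none
Why: Intramolecular Williamson etherification (4-exo-tet) helped by the gem-disubstituted alkoxide carbon, with the quaternary centre keeping its (S) configuration because only its O–H bond is involved and the inverted C4 centre being erased in step 17.

Step 13
Reactants: 18 (2S)-2-[(2R)-2,6-dimethylhept-5-en-1-yl]-2,4-dimethyloxetane
Product: 20 (4R)-5-[(2S)-2,4-dimethyloxetan-2-yl]-4-methylpentanal, via ozonide 19 (not isolated)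
Conditions: O3, CH2Cl2, −78 °C; then PPh3, −78 °C → rt
Reagents that add atoms: ozone ([O-][O+]=O)
Why: Ozonolysis with reductive work-up cleaves the only alkene, the oxetane ether being inert to ozone and PPh3.

Step 14
Reactants: 20 (4R)-5-[(2S)-2,4-dimethyloxetan-2-yl]-4-methylpentanal; 7 1-phenyl-5-{[(4E)-5-phenylpent-4-en-1-yl]sulfonyl}-1H-tetrazole
Product: 21 (2S)-2,4-dimethyl-2-[(2R,5E,9E)-2-methyl-10-phenyldeca-5,9-dien-1-yl]oxetane
Conditions: KN(SiMe3)2, DME, −60 °C → rt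
Reagents that add atoms: none
Why: Julia–Kocienski olefination, where the phenyltetrazolyl sulfone with a potassium counter-ion in DME gives the anti β-alkoxy sulfone and, after Smiles rearrangement and anti elimination, the 5E-alkene (about 95:5 expected), the oxetane being base-stable.

Step 15
Reactants: 21 (2S)-2,4-dimethyl-2-[(2R,5E,9E)-2-methyl-10-phenyldeca-5,9-dien-1-yl]oxetane
Product: 22 (4R,6R,9E,13E)-4-hydroperoxy-4,6-dimethyl-14-phenyltetradeca-9,13-dien-2-ol
Conditions: anhydrous H2O2 in Et2O (excess), TMSOTf (cat.), Et2O, −78 → 0 °C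
Reagents that add atoms: hydrogen peroxide (OO)
Why: Lewis acid-promoted perhydrolysis of the oxetane, in which H2O2 attacks the activated, more substituted ring carbon from the rear (SN2-like), inverting the (S) quaternary centre to the (R) tertiary hydroperoxide that becomes C5, while the unactivated disubstituted alkenes are spared at low temperature.

Step 16
Reactants: 22 (4R,6R,9E,13E)-4-hydroperoxy-4,6-dimethyl-14-phenyltetradeca-9,13-dien-2-ol
Product: 23 (4R,6R,9E,13E)-4-[(tert-butyldimethylsilyl)peroxy]-4,6-dimethyl-14-phenyltetradeca-9,13-dien-2-ol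
Conditions: TBSCl (1.05 equiv), imidazole, CH2Cl2, 0 °C
Reagents that add atoms: tert-butyldimethylsilyl chloride (CC(C)(C)[Si](C)(C)Cl)
Why: Chemoselective silylation, since the terminal O–H of the hydroperoxide is unhindered and several pKa units more acidic than the secondary carbinol, so one equivalent of TBSCl caps it first.

Step 17
Reactants: 23 (4R,6R,9E,13E)-4-[(tert-butyldimethylsilyl)peroxy]-4,6-dimethyl-14-phenyltetradeca-9,13-dien-2-ol
Product: 24 (4R,6R,9E,13E)-4-[(tert-butyldimethylsilyl)peroxy]-4,6-dimethyl-14-phenyltetradeca-9,13-dien-2-one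
Conditions: Dess–Martin periodinane, NaHCO3, CH2Cl2, 0 °C → rt
Reagents that add atoms: none
Why: Dess–Martin oxidation of the secondary alcohol tolerates silyl peroxides and alkenes and removes the stereorandom carbinol centre.

Step 18
Reactants: 24 (4R,6R,9E,13E)-4-[(tert-butyldimethylsilyl)peroxy]-4,6-dimethyl-14-phenyltetradeca-9,13-dien-2-one
Product: 27 (5R)-3-methoxy-3,5-dimethyl-5-[(2R,5E,9E)-2-methyl-10-phenyldeca-5,9-dien-1-yl]-1,2-dioxolane, via hydroperoxy ketone 25 (not isolated), via dioxolanol 26 (not isolated)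
Conditions: HF·pyridine, THF, 0 °C; then TsOH·H2O (cat.), MeOH, rt
Reagents that add atoms: methanol (CO)
Why: Desilylation frees the hydroperoxide, which closes onto the ketone (5-exo peroxyhemiketalisation) and is then ketalised with methanol under acid catalysis, C5 not being involved and the C3 anomer mixture being irrelevant because C3 is planarised in step 20.

Step 19
Reactants: 28 S-ethyl ethanethioate
Product: 29 {[1-(ethylsulfanyl)ethenyl]oxy}trimethylsilane
Conditions: LiN(iPr)2, TMSCl, THF, −78 °C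
Reagents that add atoms: chlorotrimethylsilane (C[Si](C)(C)Cl)
Why: Kinetic enolisation of the thioester with in situ O-silylation gives the silyl ketene thioacetal.

Step 20
Reactants: 27 (5R)-3-methoxy-3,5-dimethyl-5-[(2R,5E,9E)-2-methyl-10-phenyldeca-5,9-dien-1-yl]-1,2-dioxolane; 29 {[1-(ethylsulfanyl)ethenyl]oxy}trimethylsilane
Product: 31 S-ethyl 2-[(3S,5R)-3,5-dimethyl-5-[(2R,5E,9E)-2-methyl-10-phenyldeca-5,9-dien-1-yl]-1,2-dioxolan-3-yl]ethanethioate, via peroxycarbenium ion 30 (not isolated)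
Conditions: TiCl4, CH2Cl2, −78 °C
Reagents that add atoms: none
Why: Mukaiyama aldol-type addition, in which TiCl4 ionises the peroxyketal to the planar peroxycarbenium ion and the silyl ketene thioacetal adds to C3 from the ring face opposite the bulkier C5 side chain, setting C3 as S with only moderate selectivity expected, the C3 epimer (and any C5 epimer from steps 7 and 15) being removed by chromatography.

Step 21
Reactants: 31 S-ethyl 2-[(3S,5R)-3,5-dimethyl-5-[(2R,5E,9E)-2-methyl-10-phenyldeca-5,9-dien-1-yl]-1,2-dioxolan-3-yl]ethanethioate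
Product: 32 2-[(3S,5R)-3,5-dimethyl-5-[(2R,5E,9E)-2-methyl-10-phenyldeca-5,9-dien-1-yl]-1,2-dioxolan-3-yl]acetic acid
Conditions: LiOH, 30% H2O2, THF/H2O, 0 °C; then aq. Na2SO3; dilute HCl
Reagents that add atoms: hydrogen peroxide (OO)
Why: Thioester cleavage by hydroperoxide anion, a weakly basic α-effect nucleophile that attacks the acyl carbon faster than enolisation and β-elimination of the peroxide can occur, the tetrasubstituted dioxolane being stable to these conditions and to sulfite.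

**Compound list**
1 | 1-phenylprop-2-en-1-ol (racemic) | C=CC(O)c1ccccc1 | starting material
2 | triethyl orthoacetate | CCOC(C)(OCC)OCC | starting material
3 | {1-[(1-ethoxyethenyl)oxy]prop-2-en-1-yl}benzene | C=CC(OC(=C)OCC)c1ccccc1 | intermediate
4 | ethyl (4E)-5-phenylpent-4-enoate | CCOC(=O)CC/C=C/c1ccccc1 | intermediate
5 | (4E)-5-phenylpent-4-en-1-ol | OCCC/C=C/c1ccccc1 | intermediate
6 | 1-phenyl-5-{[(4E)-5-phenylpent-4-en-1-yl]sulfanyl}-1H-tetrazole | S(CCC/C=C/c1ccccc1)c1nnnn1-c1ccccc1 | intermediate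
7 | 1-phenyl-5-{[(4E)-5-phenylpent-4-en-1-yl]sulfonyl}-1H-tetrazole | O=S(=O)(CCC/C=C/c1ccccc1)c1nnnn1-c1ccccc1 | intermediate
8 | (R)-citronellal, (3R)-3,7-dimethyloct-6-enal | C[C@H](CCC=C(C)C)CC=O | starting material
9 | (4R)-4,8-dimethylnon-7-en-1-yne | C[C@H](CCC=C(C)C)CC#C | intermediate
10 | dimethyl[(1E,4R)-2,4,8-trimethylnona-1,7-dien-1-yl]alumane | C[C@H](CCC=C(C)C)C/C(C)=C/[Al](C)C | intermediate
11 | lithium butyl(dimethyl)[(1E,4R)-2,4,8-trimethylnona-1,7-dien-1-yl]aluminate | [Li+].C[C@H](CCC=C(C)C)C/C(C)=C/[Al-](C)(C)CCCC | intermediate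
12 | (2E,5R)-3,5,9-trimethyldeca-2,8-dien-1-ol | C[C@H](CCC=C(C)C)C/C(C)=C/CO | intermediate
13 | [(2S,3S)-3-[(2R)-2,6-dimethylhept-5-en-1-yl]-3-methyloxiran-2-yl]methanol | OC[C@@H]1O[C@@]1(C)C[C@H](C)CCC=C(C)C | intermediate
14 | (2R,3S)-3-[(2R)-2,6-dimethylhept-5-en-1-yl]-3-methyloxirane-2-carbaldehyde | O=C[C@@H]1O[C@@]1(C)C[C@H](C)CCC=C(C)C | intermediate
15 | 1-[(2S,3S)-3-[(2R)-2,6-dimethylhept-5-en-1-yl]-3-methyloxiran-2-yl]ethan-1-ol (carbinol epimers) | CC(O)[C@@H]1O[C@@]1(C)C[C@H](C)CCC=C(C)C | intermediate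
16 | (4S,6R)-4,6,10-trimethylundec-9-ene-2,4-diol (C2 epimers) | CC(O)C[C@@](C)(O)C[C@H](C)CCC=C(C)C | intermediate
17 | (4S,6R)-4-hydroxy-4,6,10-trimethylundec-9-en-2-yl 4-methylbenzenesulfonate (C2 epimers) | CC(OS(=O)(=O)c1ccc(C)cc1)C[C@@](C)(O)C[C@H](C)CCC=C(C)C | intermediate
18 | (2S)-2-[(2R)-2,6-dimethylhept-5-en-1-yl]-2,4-dimethyloxetane (C4 epimers) | CC1C[C@@](C)(O1)C[C@H](C)CCC=C(C)C | intermediate
19 | 3-{(3R)-4-[(2S)-2,4-dimethyloxetan-2-yl]-3-methylbutyl}-5,5-dimethyl-1,2,4-trioxolane | CC1C[C@@](C)(O1)C[C@H](C)CCC2OOC(C)(C)O2 | intermediate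
20 | (4R)-5-[(2S)-2,4-dimethyloxetan-2-yl]-4-methylpentanal | CC1C[C@@](C)(O1)C[C@H](C)CCC=O | intermediate
21 | (2S)-2,4-dimethyl-2-[(2R,5E,9E)-2-methyl-10-phenyldeca-5,9-dien-1-yl]oxetane | CC1C[C@@](C)(O1)C[C@H](C)CC/C=C/CC/C=C/c1ccccc1 | intermediate
22 | (4R,6R,9E,13E)-4-hydroperoxy-4,6-dimethyl-14-phenyltetradeca-9,13-dien-2-ol (C2 epimers) | CC(O)C[C@](C)(OO)C[C@H](C)CC/C=C/CC/C=C/c1ccccc1 | intermediate
23 | (4R,6R,9E,13E)-4-[(tert-butyldimethylsilyl)peroxy]-4,6-dimethyl-14-phenyltetradeca-9,13-dien-2-ol | CC(O)C[C@](C)(OO[Si](C)(C)C(C)(C)C)C[C@H](C)CC/C=C/CC/C=C/c1ccccc1 | intermediate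
24 | (4R,6R,9E,13E)-4-[(tert-butyldimethylsilyl)peroxy]-4,6-dimethyl-14-phenyltetradeca-9,13-dien-2-one | CC(=O)C[C@](C)(OO[Si](C)(C)C(C)(C)C)C[C@H](C)CC/C=C/CC/C=C/c1ccccc1 | intermediate
25 | (4R,6R,9E,13E)-4-hydroperoxy-4,6-dimethyl-14-phenyltetradeca-9,13-dien-2-one | CC(=O)C[C@](C)(OO)C[C@H](C)CC/C=C/CC/C=C/c1ccccc1 | intermediate
26 | (5R)-3,5-dimethyl-5-[(2R,5E,9E)-2-methyl-10-phenyldeca-5,9-dien-1-yl]-1,2-dioxolan-3-ol | C[C@H](CC/C=C/CC/C=C/c1ccccc1)C[C@]1(C)CC(C)(O)OO1 | intermediate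
27 | (5R)-3-methoxy-3,5-dimethyl-5-[(2R,5E,9E)-2-methyl-10-phenyldeca-5,9-dien-1-yl]-1,2-dioxolane (C3 epimers) | C[C@H](CC/C=C/CC/C=C/c1ccccc1)C[C@]1(C)CC(C)(OC)OO1 | intermediate
28 | S-ethyl ethanethioate | CC(=O)SCC | starting material
29 | {[1-(ethylsulfanyl)ethenyl]oxy}trimethylsilane | C=C(O[Si](C)(C)C)SCC | intermediate
30 | (5R)-3,5-dimethyl-5-[(2R,5E,9E)-2-methyl-10-phenyldeca-5,9-dien-1-yl]-1,2-dioxolan-3-ylium | C[C@H](CC/C=C/CC/C=C/c1ccccc1)C[C@]1(C)CC(C)=[O+]O1 | intermediate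
31 | S-ethyl 2-[(3S,5R)-3,5-dimethyl-5-[(2R,5E,9E)-2-methyl-10-phenyldeca-5,9-dien-1-yl]-1,2-dioxolan-3-yl]ethanethioate | C[C@H](CC/C=C/CC/C=C/c1ccccc1)C[C@]1(C)C[C@@](C)(CC(=O)SCC)OO1 | intermediate
32 | 2-[(3S,5R)-3,5-dimethyl-5-[(2R,5E,9E)-2-methyl-10-phenyldeca-5,9-dien-1-yl]-1,2-dioxolan-3-yl]acetic acid | C[C@H](CC/C=C/CC/C=C/c1ccccc1)C[C@]1(C)C[C@@](C)(CC(=O)O)OO1 | target

**Step count and risks**

Total: 21 steps. Longest linear sequence: 16 steps (8 → 32 through steps 5–18, 20 and 21).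

Step 14 (Julia–Kocienski). The risk is a few percent of the 5Z isomer, which cannot be separated from 21 and cannot be corrected later. The fallback sets out from 20 and comes back at 21. Aldehyde 20 is homologated with the Ohira–Bestmann reagent (K2CO3, MeOH) to (2S)-2,4-dimethyl-2-[(2R)-2-methylhex-5-yn-1-yl]oxetane F1. Hydrozirconation with Cp2Zr(H)Cl in THF gives chlorobis(cyclopentadienyl)[(1E,5R)-6-[(2S)-2,4-dimethyloxetan-2-yl]-5-methylhex-1-en-1-yl]zirconium F2, which is iodinated in the same flask (I2, 0 °C) to the geometrically pure (2S)-2-[(2R,5E)-6-iodo-2-methylhex-5-en-1-yl]-2,4-dimethyloxetane F3. Separately, commercial cyclopropyl(phenyl)methanol (OC(C1CC1)c1ccccc1) is opened with 48% HBr (Julia cyclopropylcarbinyl rearrangement) to [(1E)-4-bromobut-1-en-1-yl]benzene F4, which zinc dust and LiCl in THF convert into bromo[(3E)-4-phenylbut-3-en-1-yl]zinc F5. Pd(PPh3)4-catalysed Negishi coupling of F3 with F5 (THF, rt) proceeds with retention of both alkene geometries and gives 21.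

Step 15 (oxetane perhydrolysis). The risks are incomplete inversion at the quaternary carbon, attack at the wrong ring carbon, and acid-induced damage to the styryl diene. The fallback sets out from 18 and comes back at 27; it moves the peroxide chemistry onto the simpler alkene 18 and attaches the tail after the peroxyketal ring is closed. Oxetane 18 is opened with ethereal H2O2 and TMSOTf to (4R,6R)-4-hydroperoxy-4,6,10-trimethylundec-9-en-2-ol F6. TBSCl and imidazole give (4R,6R)-4-[(tert-butyldimethylsilyl)peroxy]-4,6,10-trimethylundec-9-en-2-ol F7, and Dess–Martin periodinane gives (4R,6R)-4-[(tert-butyldimethylsilyl)peroxy]-4,6,10-trimethylundec-9-en-2-one F8. HF·pyridine followed by TsOH in MeOH leads through (4R,6R)-4-hydroperoxy-4,6,10-trimethylundec-9-en-2-one F9 and (5R)-5-[(2R)-2,6-dimethylhept-5-en-1-yl]-3,5-dimethyl-1,2-dioxolan-3-ol F10 to (5R)-5-[(2R)-2,6-dimethylhept-5-en-1-yl]-3-methoxy-3,5-dimethyl-1,2-dioxolane F11. Ozonolysis (O3, CH2Cl2, −78 °C; Me2S) passes through 3-{(3R)-4-[(5R)-3-methoxy-3,5-dimethyl-1,2-dioxolan-5-yl]-3-methylbutyl}-5,5-dimethyl-1,2,4-trioxolane F12 to (4R)-5-[(5R)-3-methoxy-3,5-dimethyl-1,2-dioxolan-5-yl]-4-methylpentanal F13. The tetrasubstituted peroxyketal has no hydrogen next to the O–O bond and tolerates the Julia–Kocienski coupling of F13 with 7 (KN(SiMe3)2, DME, −60 °C), which gives 27.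

Step 20 (addition to the peroxycarbenium ion). The risks are low facial selectivity at C3 and Lewis acid fragmentation of the peroxide. The fallback sets out from 24 and comes back at 32; it closes the ring by C–O bond formation instead. Horner–Wadsworth–Emmons olefination of ketone 24 with triethyl phosphonoacetate and NaH (THF, 0 °C → rt) gives ethyl (5R,7R,10E,14E)-5-[(tert-butyldimethylsilyl)peroxy]-3,5,7-trimethyl-15-phenylpentadeca-2,10,14-trienoate F14 as a 2E/2Z mixture, both isomers being usable. HF·pyridine frees ethyl (5R,7R,10E,14E)-5-hydroperoxy-3,5,7-trimethyl-15-phenylpentadeca-2,10,14-trienoate F15. Without isolation, Et2NH in CF3CH2OH cyclises it by a reversible 5-exo peroxy-Michael addition, which allows the unwanted C3 epimer to be recycled, and chromatography gives ethyl 2-[(3S,5R)-3,5-dimethyl-5-[(2R,5E,9E)-2-methyl-10-phenyldeca-5,9-dien-1-yl]-1,2-dioxolan-3-yl]acetate F16. Hydrolysis with LiOH in THF/H2O gives 32.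

**Further compounds**
F1 | step 14 | (2S)-2,4-dimethyl-2-[(2R)-2-methylhex-5-yn-1-yl]oxetane | CC1C[C@@](C)(O1)C[C@H](C)CCC#C
F2 | step 14 | chlorobis(cyclopentadienyl)[(1E,5R)-6-[(2S)-2,4-dimethyloxetan-2-yl]-5-methylhex-1-en-1-yl]zirconium | CC1C[C@@](C)(O1)C[C@H](C)CC/C=C/[Zr](Cl)(C2C=CC=C2)C3C=CC=C3
F3 | step 14 | (2S)-2-[(2R,5E)-6-iodo-2-methylhex-5-en-1-yl]-2,4-dimethyloxetane | CC1C[C@@](C)(O1)C[C@H](C)CC/C=C/I
F4 | step 14 | [(1E)-4-bromobut-1-en-1-yl]benzene | BrCC/C=C/c1ccccc1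
F5 | step 14 | bromo[(3E)-4-phenylbut-3-en-1-yl]zinc | Br[Zn]CC/C=C/c1ccccc1
F6 | step 15 | (4R,6R)-4-hydroperoxy-4,6,10-trimethylundec-9-en-2-ol | CC(O)C[C@](C)(OO)C[C@H](C)CCC=C(C)C
F7 | step 15 | (4R,6R)-4-[(tert-butyldimethylsilyl)peroxy]-4,6,10-trimethylundec-9-en-2-ol | CC(O)C[C@](C)(OO[Si](C)(C)C(C)(C)C)C[C@H](C)CCC=C(C)C
F8 | step 15 | (4R,6R)-4-[(tert-butyldimethylsilyl)peroxy]-4,6,10-trimethylundec-9-en-2-one | CC(=O)C[C@](C)(OO[Si](C)(C)C(C)(C)C)C[C@H](C)CCC=C(C)C
F9 | step 15 | (4R,6R)-4-hydroperoxy-4,6,10-trimethylundec-9-en-2-one | CC(=O)C[C@](C)(OO)C[C@H](C)CCC=C(C)C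
F10 | step 15 | (5R)-5-[(2R)-2,6-dimethylhept-5-en-1-yl]-3,5-dimethyl-1,2-dioxolan-3-ol | C[C@H](CCC=C(C)C)C[C@]1(C)CC(C)(O)OO1
F11 | step 15 | (5R)-5-[(2R)-2,6-dimethylhept-5-en-1-yl]-3-methoxy-3,5-dimethyl-1,2-dioxolane | C[C@H](CCC=C(C)C)C[C@]1(C)CC(C)(OC)OO1
F12 | step 15 | 3-{(3R)-4-[(5R)-3-methoxy-3,5-dimethyl-1,2-dioxolan-5-yl]-3-methylbutyl}-5,5-dimethyl-1,2,4-trioxolane | C[C@H](CCC2OOC(C)(C)O2)C[C@]1(C)CC(C)(OC)OO1
F13 | step 15 | (4R)-5-[(5R)-3-methoxy-3,5-dimethyl-1,2-dioxolan-5-yl]-4-methylpentanal | C[C@H](CCC=O)C[C@]1(C)CC(C)(OC)OO1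
F14 | step 20 | ethyl (5R,7R,10E,14E)-5-[(tert-butyldimethylsilyl)peroxy]-3,5,7-trimethyl-15-phenylpentadeca-2,10,14-trienoate | CCOC(=O)C=C(C)C[C@](C)(OO[Si](C)(C)C(C)(C)C)C[C@H](C)CC/C=C/CC/C=C/c1ccccc1
F15 | step 20 | ethyl (5R,7R,10E,14E)-5-hydroperoxy-3,5,7-trimethyl-15-phenylpentadeca-2,10,14-trienoate | CCOC(=O)C=C(C)C[C@](C)(OO)C[C@H](C)CC/C=C/CC/C=C/c1ccccc1
F16 | step 20 | ethyl 2-[(3S,5R)-3,5-dimethyl-5-[(2R,5E,9E)-2-methyl-10-phenyldeca-5,9-dien-1-yl]-1,2-dioxolan-3-yl]acetate | C[C@H](CC/C=C/CC/C=C/c1ccccc1)C[C@]1(C)C[C@@](C)(CC(=O)OCC)OO1
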